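## Retrosynthetic overview

1. Cembrane numbering: C1 = lactone β-CH, C14 = lactone O–CH, C15(=C17H2)–C16(=O)O; the target is (1S,3R,4S,7R,8S,12S,13R,14R). The route avoids the usual C1–C14 Barbier/NHK macro-allylation–lactonisation with a pre-built THF fragment.
2. THF ring last: an acetolytic transannular cascade on the (3R,4R,7R,8R)-bis-epoxide of a 3E,7E-cembradienolide (O7→C4, AcOH→C8) sets C3, C4, C7, C8 and the 8-OAc/3-OH pattern in one step.
3. cis-α-Methylene lactone from a macrocyclic butenolide by face-selective CuH 1,4-reduction with Mannich methylenation (sets C1).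
4. 14-membered ring by a macrocyclic vinylogous Mukaiyama aldol (C13–C14) of a 4-alkyl-2-silyloxyfuran onto an α-methyl aldehyde (sets C13, C14).
5. Seco chain = farnesol (C2–C13 plus all three methyls; C12 by Ru–BINAP hydrogenation) + 4-stannylbutenolide (Stille). Ring order: butenolide (bought) → 14-membered carbocycle → THF.

Assumptions: the Ru–BINAP facial sense for the 2-methyl allylic alcohol is taken to follow the geraniol model, and the D-fructose-derived Shi ketone is taken to give (R,R)-epoxides from the E-trisubstituted olefins of macrocycle 12. Nothing here has been run; the selectivities in Steps 7, 11 and 12 are predictions.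

## Route

**Step 1**
Reactants: 1, (2E,6E)-farnesol
Product: 2, (2E,6E)-farnesyl acetate
Conditions: Ac2O, pyridine, DMAP (cat.), CH2Cl2, 0 °C→rt
Reagents that add atoms: acetic anhydride, CC(=O)OC(C)=O
Why: Standard DMAP-catalysed O-acetylation; the acetate protects the alcohol and later serves as the π-allyl leaving group; no stereocentre formed.

**Step 2**
Reactants: 2
Product: 3, (2E,6E,10E)-12-hydroxy-3,7,11-trimethyldodeca-2,6,10-trien-1-yl acetate
Conditions: SeO2 (0.3 eq), t-BuOOH, salicylic acid (cat.), CH2Cl2, rt; then NaBH4, MeOH, 0 °C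
Reagents that add atoms: selenium dioxide, O=[Se]=O; tert-butyl hydroperoxide, CC(C)(C)OO
Why: Sharpless–Umbreit catalytic SeO2 allylic oxidation (ene/[2,3]-shift) is selective for the E-methyl of the terminal isopropylidene and gives the E-allylic alcohol; NaBH4 returns any over-oxidised enal.

**Step 3**
Reactants: 3
Product: 4, (2E,6E,11S)-12-hydroxy-3,7,11-trimethyldodeca-2,6-dien-1-yl acetate
Conditions: Ru(OAc)2[(S)-BINAP] (1 mol%), H2 (50–100 atm), MeOH, rt
Reagents that add atoms: none
Why: Noyori hydroxyl-directed asymmetric hydrogenation reduces only the olefin bearing the free allylic OH (isolated trisubstituted olefins and the allylic acetate are inert) and the ligand-selected face sets C12 (S), sense assigned by analogy with geraniol → (R)-citronellol.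

**Step 4**
Reactants: 5, 4-bromofuran-2(5H)-one
Product: 6, 4-(tributylstannyl)furan-2(5H)-one
Conditions: (Bu3Sn)2, Pd(PPh3)4 (cat.), THF, 65 °C
Reagents that add atoms: hexabutylditin, CCCC[Sn](CCCC)(CCCC)[Sn](CCCC)(CCCC)CCCC
Why: Pd(0)-catalysed stannylation of an activated vinyl bromide with a distannane (oxidative addition, Sn–Sn transmetalation, reductive elimination); no stereocentre.

**Step 5**
Reactants: 4 and 6
Product: 7, 4-[(2E,6E,11S)-12-hydroxy-3,7,11-trimethyldodeca-2,6-dien-1-yl]furan-2(5H)-one
Conditions: Pd2(dba)3 (5 mol%), LiCl (3 eq), DMF, 40 °C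
Reagents that add atoms: none
Why: Stille coupling of an allylic acetate with a vinylstannane through a π-allyl-Pd chloride forms C1–C2 at the primary allyl terminus with retention of the E-olefin; the free primary OH is tolerated.

**Step 6**
Reactants: 7
Product: 8, (2S,6E,10E)-2,6,10-trimethyl-12-(5-oxo-2,5-dihydrofuran-3-yl)dodeca-6,10-dienal
Conditions: Dess–Martin periodinane, NaHCO3, CH2Cl2, 0 °C→rt
Reagents that add atoms: none
Why: Buffered Dess–Martin oxidation gives the α-methyl aldehyde without epimerising C12 and without touching the butenolide or olefins.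

**Step 7**
Reactants: 8
Product: 9, (3E,7E,12S,13R,14R)-13-hydroxycembra-1(15),3,7-trien-16,14-olide (14-membered carbocycle fused at C1/C14 to the butenolide)
Conditions: TBSOTf (1.1 eq), Et3N (1.3 eq), CH2Cl2, −78→0 °C; pentane filtration; then syringe-pump addition to BF3·OEt2 (3 eq), CH2Cl2 (1 mM), −78 °C; aq NaHCO3
Reagents that add atoms: none
Why: Proposed new method: soft enolisation converts the butenolide (much faster than the aldehyde) into the aromatic 4-alkyl-2-silyloxyfuran, whose γ-carbon (C14) then adds intramolecularly to the BF3-activated aldehyde through an open transition state to close the 14-membered ring, the intrinsic threo (C13/C14) and Felkin (C12/C13) preferences both leading to (13R,14R); closest known reactions are intermolecular BF3-mediated vinylogous Mukaiyama aldol additions of 2-silyloxyfurans to α-branched aldehydes and silylative intramolecular aldol cyclisations of lactone aldehydes.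

**Step 8**
Reactants: 9
Product: 10, (3E,7E,12S,13R,14R)-13-acetoxycembra-1(15),3,7-trien-16,14-olide
Conditions: Ac2O, pyridine, CH2Cl2, rt (no DMAP or Et3N)
Reagents that add atoms: acetic anhydride, CC(=O)OC(C)=O
Why: Simple acylation of the secondary alcohol; only the weak base pyridine is used so the acidic butenolide γ-H (C14) is not epimerised.

**Step 9**
Reactants: 10
Product: 11, (1S,3E,7E,12S,13R,14R)-13-acetoxy-17-(dimethylamino)cembra-3,7-dien-16,14-olide (cis-fused lactone, C15 epimer mixture)
Conditions: [(Ph3P)CuH]6 (5 mol%), PhMe2SiH (1.5 eq), toluene, 0 °C→rt; then CH2=NMe2+ I− (2 eq), CH2Cl2, rt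
Reagents that add atoms: Eschenmoser's salt, C=[N+](C)C.[I-]
Why: Stryker-type CuH 1,4-hydrosilylation delivers hydride to C1 on the butenolide face anti to C13 (the face not spanned by the macrocycle), giving the cis-fused (1S) lactone, and the resulting silyl ketene acetal is trapped in a Mannich reaction, so the C13 acetate is never enolised.

**Step 10**
Reactants: 11
Product: 12, (1S,3E,7E,12S,13R,14R)-13-acetoxycembra-3,7,15(17)-trien-16,14-olide
Conditions: MeI, THF/MeOH, rt; then aq NaHCO3, CH2Cl2, rt
Reagents that add atoms: none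
Why: N-Quaternisation followed by mild-base E1cB (Hofmann-type) elimination of trimethylamine gives the exocyclic α-methylene lactone without isomerisation to the endocyclic butenolide.

**Step 11**
Reactants: 12
Product: 13, (1S,3R,4R,7R,8R,12S,13R,14R)-13-acetoxy-3,4:7,8-diepoxycembr-15(17)-en-16,14-olide
Conditions: D-fructose-derived Shi ketone (0.6 eq), Oxone, K2CO3, Bu4NHSO4, MeCN/DMM–aq Na2B4O7/EDTA (pH ≈ 10.5), 0 °C, 2 h
Reagents that add atoms: Oxone (potassium peroxymonosulfate), [K+].[O-]S(=O)(=O)OO
Why: Shi asymmetric epoxidation (chiral dioxirane, spiro transition state) converts both electron-rich E-trisubstituted olefins into (R,R)-epoxides on their peripheral faces, while the electron-poor α-methylene lactone is not oxidised.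

**Step 12**
Reactants: 13
Product: 14, target, (1S,3R,4S,7R,8S,12S,13R,14R)-8,13-diacetoxy-4,7-epoxy-3-hydroxycembr-15(17)-en-16,14-olide
Conditions: AcOH (20 eq), (CF3)2CHOH, 0 °C→rt
Reagents that add atoms: acetic acid, CC(=O)O
Why: Proposed new method: H-bond activation of the 3,4-epoxide triggers 5-exo attack of the 7,8-epoxide oxygen at tertiary C4 (inversion, 4R→4S, releasing 3-OH), and the resulting bicyclic epoxonium is opened by acetic acid at tertiary C8 (inversion, 8R→8S), so like-configured epoxides give the cis-2,5-THF with free 3-OH and 8-OAc directly; closest known reactions are acid-mediated 1,5-diepoxide → tetrahydrofuran epoxonium cascades and transannular diepoxide solvolyses in carboxylic acids.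

## Compound list

1 | (2E,6E)-farnesol | CC(C)=CCC/C(C)=C/CC/C(C)=C/CO | starting material
2 | (2E,6E)-farnesyl acetate | CC(C)=CCC/C(C)=C/CC/C(C)=C/COC(C)=O | intermediate
3 | (2E,6E,10E)-12-hydroxy-3,7,11-trimethyldodeca-2,6,10-trien-1-yl acetate | OC/C(C)=C/CC/C(C)=C/CC/C(C)=C/COC(C)=O | intermediate
4 | (2E,6E,11S)-12-hydroxy-3,7,11-trimethyldodeca-2,6-dien-1-yl acetate | OC[C@@H](C)CCC/C(C)=C/CC/C(C)=C/COC(C)=O | intermediate
5 | 4-bromofuran-2(5H)-one | O=C1C=C(Br)CO1 | starting material
6 | 4-(tributylstannyl)furan-2(5H)-one | CCCC[Sn](CCCC)(CCCC)C1=CC(=O)OC1 | intermediate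
7 | 4-[(2E,6E,11S)-12-hydroxy-3,7,11-trimethyldodeca-2,6-dien-1-yl]furan-2(5H)-one | OC[C@@H](C)CCC/C(C)=C/CC/C(C)=C/CC1=CC(=O)OC1 | intermediate
8 | (2S,6E,10E)-2,6,10-trimethyl-12-(5-oxo-2,5-dihydrofuran-3-yl)dodeca-6,10-dienal | O=C[C@@H](C)CCC/C(C)=C/CC/C(C)=C/CC1=CC(=O)OC1 | intermediate
9 | (3E,7E,12S,13R,14R)-13-hydroxycembra-1(15),3,7-trien-16,14-olide | O=C1O[C@H]2[C@H](O)[C@@H](C)CCC/C(C)=C/CC/C(C)=C/CC2=C1 | intermediate
10 | (3E,7E,12S,13R,14R)-13-acetoxycembra-1(15),3,7-trien-16,14-olide | O=C1O[C@H]2[C@H](OC(C)=O)[C@@H](C)CCC/C(C)=C/CC/C(C)=C/CC2=C1 | intermediate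
11 | (1S,3E,7E,12S,13R,14R)-13-acetoxy-17-(dimethylamino)cembra-3,7-dien-16,14-olide (C15 epimers) | CN(C)CC1C(=O)O[C@H]2[C@H](OC(C)=O)[C@@H](C)CCC/C(C)=C/CC/C(C)=C/C[C@@H]12 | intermediate
12 | (1S,3E,7E,12S,13R,14R)-13-acetoxycembra-3,7,15(17)-trien-16,14-olide | C=C1C(=O)O[C@H]2[C@H](OC(C)=O)[C@@H](C)CCC/C(C)=C/CC/C(C)=C/C[C@@H]12 | intermediate
13 | (1S,3R,4R,7R,8R,12S,13R,14R)-13-acetoxy-3,4:7,8-diepoxycembr-15(17)-en-16,14-olide | C=C1C(=O)O[C@H]2[C@H](OC(C)=O)[C@@H](C)CCC[C@@]3(C)O[C@@H]3CC[C@@]4(C)O[C@@H]4C[C@@H]12 | intermediate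
14 | (1S,3R,4S,7R,8S,12S,13R,14R)-8,13-diacetoxy-4,7-epoxy-3-hydroxycembr-15(17)-en-16,14-olide (CID10479028) | C=C1C(=O)O[C@H]2[C@H](OC(C)=O)[C@@H](C)CCC[C@](C)(OC(C)=O)[C@H]3CC[C@](C)(O3)[C@H](O)C[C@@H]12 | target

## Totals and risks

Total step count: 12. Longest linear sequence: 11 (farnesol → target; Steps 1–3 and 5–12).

Three steps most likely to fail:

1. **Step 7 (macrocyclic vinylogous aldol: ring closure and C13/C14 control).** Fallback: reverse the bond order. Run an intermolecular BF3 vinylogous aldol between the aldehyde from 4 (allylic acetate retained) and 4-(tributylstannyl)-2-(TBSO)furan, then close the ring at C1–C2 by an intramolecular π-allyl/vinylstannane Stille coupling.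
2. **Step 12 (cascade direction: acetate capture at C4 instead of C8, or elimination at C8).** Fallback: differentiate the olefins and open the epoxides one at a time. On open-chain 4 the C2 acetate deactivates C3=C4, so only C7=C8 is Shi-epoxidised, using the appropriate ketone enantiomer; acetolyse at C8, carry the 7-OH as a silyl ether through macrocyclisation, and close the THF late by a single 3,4-epoxidation followed by 7-OH 5-exo opening.
3. **Step 11 (facial selectivity of the double Shi epoxidation on the conformationally biased macrocycle).** Fallback: move the oxidation before ring closure. Carry out the Shi bis-epoxidation (ketone enantiomer as required for the target) and acetolytic THF cascade on open-chain 7 (primary OH silylated, pure reagent control), then deprotect, oxidise, and run the macrocyclic vinylogous aldol and reduction/methylenation on the THF-containing chain.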